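- A leftover is what I watch in Tuesday's flask. If free catalyst and impurity combine one to one, as the candidate step free catalyst + impurity -> spent catalyst says, then c(impurity) of 1.1 mM against c(free catalyst) of 0.79 mM leaves 0.310 mM of impurity once the catalyst is taken up.

| setting | Tuesday's | Monday's | flask |
|---|---|---|---|
| starting material | 0.95 M | 1.9 M | 0.95 M |
| second substrate | 0.475 M | 0.475 M | 0.475 M |
| reagent | 0.76 M | 0.76 M | 0.760 M |
| free catalyst | 0.79 mM | 0.79 mM | 0.79 mM |
| impurity | 1.1 mM | 1.1 mM | 1.1 mM |
| temperature | 80 °C | 86 °C | 80 °C |
| remark | the very flask that is asked about, followed so far | run made earlier |  |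
| time |  |  | 8.0 d |

| run | time / h | target / % | starting material / % |
|---|---|---|---|
| Tuesday's | 25.0 | 22.5 | 76.9 |
| Tuesday's | 72.0 | 22.7 | 75.8 |
| Tuesday's | 120 | 22.2 | 77.2 |
| Tuesday's | 192 | 23.8 | 76.7 |
| Monday's | 3.00 | 11.6 | 88.0 |
| Monday's | 6.00 | 14.8 | 84.8 |
| Monday's | 10.0 | 17.7 | 81.3 |
| Monday's | 12.0 | 18.4 | 81.3 |

(standard deviation of a reading: 0.5 percentage points)

- noon: at 8.0 d raise the temperature by 10 K, then wait 8.0 d
- dusk: change nothing and wait 8.0 d more
- spring: at 8.0 d add reagent, 50.0 % of the amount charged, then wait 8.0 d
- winter: at 8.0 d take out 90 % of the target then present, then wait 8.0 d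
- dawn: at 8.0 d add free catalyst, 50.0 % of the amount charged, then wait 8.0 d

- target, in percent of the starting material first charged, at 8.0 d
- which option adds most target ("none" when 2 percentage points or less is all one gets) (noon / dusk / spring / winter / dawn / none)
- target present, with what was taken out counted in, in percent of the starting material first charged, after dusk
- target present, with what was taken out counted in, in percent of the starting material first charged, after winter

- target taken out counts as made
- the numbers in the tables scatter with a standard deviation of 0.5 percentage points
- candidate steps: free catalyst + impurity -> spent catalyst; reagent + catalyst intermediate A <-> free catalyst + target; starting material + free catalyst <-> catalyst intermediate A; second substrate + free catalyst <-> catalyst intermediate B; reagent + catalyst intermediate B -> free catalyst + second product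
- additions bring no volume worth counting

- The shortest rung of my ladder is hours. In Monday's flask the first 3.00 h bring 11.6 % of target, but the stretch from 10.0 h to 12.0 h brings 0.7 percentage points, so I expect the catalyst to work there for hours.
- The next rung is a day. Tuesday's flask stands at 22.5 % at 25.0 h and at 23.8 % at 192 h, with a scatter of 0.5 points. I read the four readings as one plateau with mean 22.8 %, and I commit to that value for now, for dusk and for winter.
- Running out of reagent does not account for the stop in Tuesday's flask: even if the whole charge of second substrate had used reagent, 0.0684 M of it would remain.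
- Now I follow one catalyst molecule. Each time it comes back free, it either starts another round or meets impurity. I call the target made per catalyst charged the turnover number; read off the plateau of Tuesday's flask it is 274, so in that flask its chance of dying is, on average, about one in that number for each target made.
- So I expect nothing from noon, spring or winter, since they give no new catalyst. Dawn adds 0.395 mM, more than the leftover of impurity, and if each added molecule earns the same turnover number, my estimate is 11 points, against a margin of 2 points.
- The forecast gives 23 % (22.3 % to 23.8 %), above my 22.8 %, 23.1 % after dusk, 23.3 % after winter and dawn as best, reading the curves as “catalyst killed by impurity, which is in excess”.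
- The flask gives 23.3 % at 8.0 d, 23.3 % after dusk and 23.3 % after winter; dawn adds 17 points, and noon, dusk, spring and winter add 0 points each.

    free catalyst + impurity → spent catalyst (k = 12.0 M⁻¹ min⁻¹, Ea = 56.0 kJ mol⁻¹)
    reagent + catalyst intermediate A ⇌ free catalyst + target (K = 0.890, k = 5.70 M⁻¹ min⁻¹, Ea = 73.0 kJ mol⁻¹, ΔH = −27.0 kJ mol⁻¹)
    starting material + free catalyst ⇌ catalyst intermediate A (K = 2.60 M⁻¹, k = 4.10 M⁻¹ min⁻¹, Ea = 48.0 kJ mol⁻¹, ΔH = 0 kJ mol⁻¹)
    second substrate + free catalyst ⇌ catalyst intermediate B (K = 0.690 M⁻¹, k = 2.40 M⁻¹ min⁻¹, Ea = 52.0 kJ mol⁻¹, ΔH = −22.0 kJ mol⁻¹)
    reagent + catalyst intermediate B → free catalyst + second product (k = 1.80 M⁻¹ min⁻¹, Ea = 55.0 kJ mol⁻¹)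
    (constants at 80 °C)

- In the flask at 192 h spent catalyst stands at 100 % of the catalyst charged and impurity at 28 % of its charge, which is 0.308 mM, the leftover. The catalyst added at dawn earns 401 turnovers per molecule, against my 274. In the neighbour flask with 3.0 M of reagent, impurity again ends at 28 % of its charge and spent catalyst at 100 %, while target reaches 31.6 %, a turnover number of 380.

All runs were computed for substances that don't exist; noise was put on by code.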